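## Structural features

The target is a trans-2,3-dibenzyl-γ-butyrolactone (an oxolan-2-one of the dibenzylbutyrolactone lignan type), C23H28O7. C3 carries a 3,4-dimethoxybenzyl group (ring A) and C4 a 3,4,5-trimethoxybenzyl group (ring B), each joined to the lactone through one CH2; C5 is an unsubstituted OCH2. The two stereocentres C3 and C4 are adjacent, both R, with the benzyl groups trans. C3 is α to the carbonyl, epimerisable and thermodynamically trans, so it can be corrected late; C4 has no acidic hydrogen and must be installed with full absolute control. Fragile points are the lactone (opened by hydroxide or hard nucleophiles, reclosing on acidification), the electron-rich arenes (oxidants, strong electrophiles) and the aryl methyl ethers (strong Lewis acids). The real difficulty is twofold: the absolute configuration of the isolated centre C4, and the unambiguous placement of two very similar benzyl groups on C3 and C4. The key step exploits the fact that C4, C5 and the CH2 between C4 and ring B form a three-carbon unit that maps onto epichlorohydrin. If that CH2 is also bonded to C3, a cyclopropane fused across C3–C4 results, whose CH2 becomes electrophilic once C3 bears a second acyl group.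

## Logic of the disconnections

**12 ⇒ 10.** No skeletal bond of 12 is cut; the C3–H bond is exchanged for a C3–CO2Me bond. This makes C3 the central carbon of a 1,3-dicarbonyl unit, which is what allows it to appear as a stabilised enolate in the step before. The price is one carbon to be removed. The forward step must lose the ester without damaging the lactone and must leave C3 under thermodynamic control; the C3 epimer 11 that forms on the way has to drain into 12, which is possible because C4 is inert to base.

**10 ⇒ 5 + 7 + 8.** Two bonds are cut: C3–CH2 on the ring A side, and the bond between the ipso carbon of ring B and its benzylic CH2. That CH2 is reconnected to C3, so that it becomes the methylene of a cyclopropane fused across C3–C4. Both aryl groups leave in one operation, the problem shrinks to a seven-carbon bicycle, and the two benzyl groups can no longer be confused because they enter by different mechanisms (nucleophile 7, electrophile 8). The forward step must attack the cyclopropane CH2 and not the ring-fusion CH, must spare both carbonyl groups, and needs an enolate reactive enough to be benzylated in the same flask.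

**5 ⇒ 1 + 2.** The two cyclopropane bonds to C1 (C1–C5 and C1–C6) and the acyl–oxygen bond of the lactone are cut. This leads to two commodity chemicals and takes the only persistent stereocentre from the chiral pool. The forward step must follow one pathway (epoxide opening first, through 3 and 4), because the other order of events gives the enantiomer; the single inversion in the ring closure then defines C5 of 5.

**7 ⇒ 6.** The carbon–magnesium bond is cut. Only clean metal insertion into an electron-rich aryl bromide is required.

## Other disconnections considered

**Alternative 1:** The cut removes the carbonyl carbon from the ring (bonds C2–C3 and C2–O1). This leaves carbon monoxide and the homopropargylic alcohol A1, (R)-4-(3,4-dimethoxyphenyl)-2-(3,4,5-trimethoxybenzyl)but-3-yn-1-ol.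
- Forward key step: Pd(OAc)2 (divalent palladium) with 1,4-bis(diphenylphosphino)butane and an acid co-catalyst under CO would add hydrogen and the alkoxycarbonyl group syn across the alkyne and close the lactone as the (E)-benzylidene compound A2. Hydrogenation of the exocyclic alkene and base equilibration at C3 would then lead through 11 to 12.
- In favour: ring and carbonyl are made in one catalytic, fully atom-economic step, and the syn mechanism fixes the alkene geometry. On atom economy and ring construction this plan is the better one. C4 is set before the key step and only carried through, as in the chosen plan, so the two are equal in stereochemical logic.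
- Against: the stereocentre of A1 is propargylic and β to oxygen and has no short chiral-pool source. An auxiliary-based sequence of several steps with an epimerisable intermediate would be needed before the key step.
- Against: the carbonylation regiochemistry (five-membered alkylidene lactone against a six-membered unsaturated lactone) depends on ligand and acid, and pressurised CO is required.
- Against: two operations remain after the key step, because hydrogen should add anti to the C4 substituent and give mainly 11.
- Step economy: roughly twice as long as the chosen four steps.

**Alternative 2:** The cut is the C3–C4 bond together with a temporary bond between C3 and the benzylic carbon of ring B. This leads to the acyclic diazo ester A3, (E)-3-(3,4,5-trimethoxyphenyl)prop-2-en-1-yl 2-diazo-3-(3,4-dimethoxyphenyl)propanoate.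
- Forward key step: chiral Rh2(PTTL)4 (divalent rhodium; the enantiomer that leads to A4) would generate the carbene, which adds to the tethered (E)-alkene to give the cyclopropane-fused lactone A4 with the aryl group exo. Hydrogenolysis (H2, Pd/C) of the C1–C6 bond, which is both benzylic and α to the carbonyl, and equilibration at C3 would give 12.
- In favour: every carbon and both aryl groups are in place in A3 after a simple ester formation. The key step closes the lactone and sets C4 by catalyst control, so either enantiomer is available without chiral-pool material. In convergence it is at least the equal of the chosen plan.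
- Against: an α-alkyl α-diazo ester with benzylic β-hydrogens is prone to 1,2-hydride migration, and the enantioselectivity of this catalyst in an intramolecular reaction of a trans-disubstituted allyl ester is not assured. In the chosen plan the configuration is bought.
- Against: diazo transfer onto a simple ester needs a temporary activating acyl group, and diazo compounds must be handled.
- Against: the hydrogenolysis has to distinguish C1–C6 from the also benzylic C5–C6 bond; cleavage of the wrong bond would move both benzyl groups onto C3.
- Step economy: about six steps against four.

**Alternative 3:** Two cuts are made. The first is the C3–CH2 bond to ring A (an enolate alkylation). The second is the O1–C5 bond of the remaining monosubstituted lactone A6, which is traced back to the achiral cyclobutanone A5, 3-(3,4,5-trimethoxybenzyl)cyclobutan-1-one.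
- Forward key step: a chiral Baeyer–Villiger catalyst (for example a chiral Brønsted acid with aqueous H2O2, or a Baeyer–Villiger monooxygenase) would insert oxygen into one of the two enantiotopic C(O)–CH2 bonds of A5 to give (R)-A6. Deprotonation with LDA and alkylation with 8 anti to the C4 substituent would then give 12 directly.
- In favour: the stereocentre is created catalytically from a prochiral substrate. The path from key product to target is one well-established trans-selective alkylation, with no ester to remove and no separate equilibration, so after the key step this plan is the better one.
- Common ground: A6 is what the chosen route would give if the ester were removed before the second benzyl group went on, so both plans rest on the same logic at C4.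
- Against: desymmetrising Baeyer–Villiger reactions of 3-benzylcyclobutanones usually fall short of complete enantioselectivity, and a peroxide is not an ideal partner for the electron-rich ring B. The chosen plan takes C4 from a commodity chemical of high enantiomeric purity.
- Against: A5 is not commercial and needs a ketene [2+2] cycloaddition and dechlorination sequence of about three steps, and the LDA alkylation carries a dialkylation risk that the blocked C3 of 10 excludes.
- Step economy: about five steps against four.

Key step: step 3

Remark: the configurations of 2, 5, 10 and 12 were re-derived atom by atom and agree with one another, so no structure had to be changed; 8 is treated as a purchased reagent that is kept cold and used promptly, because electron-rich benzylic bromides self-condense on storage.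

## Route

Step 1
Reactants: 1 dimethyl malonate; 2 (R)-epichlorohydrin [(2R)-2-(chloromethyl)oxirane]
Product: 5 methyl (1S,5R)-2-oxo-3-oxabicyclo[3.1.0]hexane-1-carboxylate, via epoxy malonate 3 (not isolated), via hydroxymethylcyclopropane diester 4 (not isolated)
Conditions: NaOMe (1.05 equiv), MeOH, rt → reflux, 18 h; AcOH quench
Reagents that add atoms: none
Why: Tandem malonate alkylation, cyclopropanation and lactonisation: the malonate anion opens the epoxide of 2 at its CH2 terminus, the alkoxide displaces chloride to give epoxide 3, and the re-formed carbanion closes the three-membered ring by 3-exo-tet attack to give alkoxide 4, which lactonises onto the cis ester. The single inversion at the epoxide CH turns C2 of 2 into C5 (R) of 5, and the cis ring fusion fixes C1 as S.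

Step 2
Reactants: 6 5-bromo-1,2,3-trimethoxybenzene
Product: 7 3,4,5-trimethoxyphenylmagnesium bromide (THF solution, titrated and used directly)
Conditions: Mg turnings, I2 (cat.), THF, 50 °C
Reagents that add atoms: magnesium, [Mg]
Why: Grignard reagent formation by insertion of zerovalent magnesium into the aryl C–Br bond; the methyl ethers are inert and the substrate has no acidic or electrophilic group.

Step 3
Reactants: 5 methyl (1S,5R)-2-oxo-3-oxabicyclo[3.1.0]hexane-1-carboxylate; 7 3,4,5-trimethoxyphenylmagnesium bromide; 8 3,4-dimethoxybenzyl bromide
Product: 10 methyl (3R,4R)-3-(3,4-dimethoxybenzyl)-2-oxo-4-(3,4,5-trimethoxybenzyl)oxolane-3-carboxylate, via magnesium enolate 9 (not isolated)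
Conditions: CuI (10 mol %), THF, −40 °C, slow addition of 7 (1.2 equiv), → −20 °C; then DMPU, 8 (1.5 equiv), −20 °C → rt; aq. NH4Cl
Reagents that add atoms: none
Why: Transmetalation of 7 with CuI (monovalent copper) gives an aryl cuprate that attacks the unsubstituted cyclopropane carbon C6 of 5 from the rear of the C1–C6 bond in an SN2-like oxidative addition; reductive elimination from the transient trivalent copper species forms the ring B–CH2 bond and releases the chelated magnesium enolate 9. The closest known reaction type is the copper-catalysed homoconjugate (1,5-) addition of Grignard reagents to cyclopropane-1,1-dicarbonyl compounds, established for this bicyclic lactone ester class, combined with C-benzylation of an α-alkoxycarbonyl lactone enolate as in a tandem conjugate addition–alkylation. No ring is closed; the three-membered ring is opened and the lactone stays intact. Attack at C6 and not at the ring-fusion carbon C5 follows from the lower substitution of C6 and from the fact that only C1–C6 cleavage keeps the five-membered lactone while placing the charge on the doubly acyl-stabilised C1. Carbonyl addition of 7 is held back by the copper catalyst, the low temperature and the slow addition, and once 9 has formed both carbonyl groups are masked in the enolate. C5 of 5 is not touched and becomes C4 (R) of 10. The new quaternary centre C3 arises when 8 approaches the planar enolate on the face opposite the adjacent 3,4,5-trimethoxybenzyl group, which should favour the (3R) isomer; this selectivity is not critical because C3 is reset in step 4. DMPU loosens the magnesium chelate so that C-alkylation by the reactive benzylic bromide should proceed at or slightly above room temperature, and the small excess of 7 is consumed by the excess of 8.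

Step 4
Reactants: 10 methyl (3R,4R)-3-(3,4-dimethoxybenzyl)-2-oxo-4-(3,4,5-trimethoxybenzyl)oxolane-3-carboxylate
Product: 12 (3R,4R)-3-(3,4-dimethoxybenzyl)-4-(3,4,5-trimethoxybenzyl)oxolan-2-one, via cis lactone 11 (not isolated)
Conditions: LiCl (3 equiv), H2O (2 equiv), DMSO, 150 °C; then DBU (0.5 equiv), 60 °C; 1 M HCl work-up
Reagents that add atoms: none
Why: Krapcho demethoxycarbonylation: chloride demethylates the ester by SN2 at the methyl group, the carboxylate loses CO2, and water protonates the lactone enolate to give 12 together with its cis epimer 11. DBU then equilibrates the acidic C3 centre through the enolate to the thermodynamically preferred trans (3R,4R) arrangement, while C4 has no acidic hydrogen and keeps the configuration brought in with 2; the acidic work-up recloses any lactone opened by hydroxide.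

## Compound list

1 | dimethyl malonate | COC(=O)CC(=O)OC | starting material
2 | (R)-epichlorohydrin, (2R)-2-(chloromethyl)oxirane | ClC[C@H]1CO1 | starting material
3 | dimethyl 2-{[(2R)-oxiran-2-yl]methyl}propanedioate | COC(=O)C(C[C@@H]1CO1)C(=O)OC | intermediate (not isolated)
4 | dimethyl (2R)-2-(hydroxymethyl)cyclopropane-1,1-dicarboxylate (present as its sodium alkoxide) | OC[C@@H]1CC1(C(=O)OC)C(=O)OC | intermediate (not isolated)
5 | methyl (1S,5R)-2-oxo-3-oxabicyclo[3.1.0]hexane-1-carboxylate | O=C1OC[C@@H]2C[C@]12C(=O)OC | intermediate
6 | 5-bromo-1,2,3-trimethoxybenzene | COc1cc(Br)cc(OC)c1OC | starting material
7 | 3,4,5-trimethoxyphenylmagnesium bromide | COc1cc([Mg]Br)cc(OC)c1OC | intermediate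
8 | 3,4-dimethoxybenzyl bromide, 4-(bromomethyl)-1,2-dimethoxybenzene | COc1ccc(CBr)cc1OC | starting material
9 | bromomagnesium (4R)-3-(methoxycarbonyl)-4-(3,4,5-trimethoxybenzyl)-4,5-dihydrofuran-2-olate | COC(=O)C1=C(O[Mg]Br)OC[C@@H]1Cc1cc(OC)c(OC)c(OC)c1 | intermediate (not isolated)
10 | methyl (3R,4R)-3-(3,4-dimethoxybenzyl)-2-oxo-4-(3,4,5-trimethoxybenzyl)oxolane-3-carboxylate | COc1ccc(C[C@@]2(C(=O)OC)C(=O)OC[C@@H]2Cc2cc(OC)c(OC)c(OC)c2)cc1OC | intermediate
11 | (3S,4R)-3-(3,4-dimethoxybenzyl)-4-(3,4,5-trimethoxybenzyl)oxolan-2-one (cis epimer) | COc1ccc(C[C@@H]2C(=O)OC[C@@H]2Cc2cc(OC)c(OC)c(OC)c2)cc1OC | intermediate (not isolated)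
12 | (3R,4R)-3-(3,4-dimethoxybenzyl)-4-(3,4,5-trimethoxybenzyl)oxolan-2-one | COc1ccc(C[C@H]2C(=O)OC[C@@H]2Cc2cc(OC)c(OC)c(OC)c2)cc1OC | target

## Step count and least certain steps

Total step count: 4. Longest linear sequence: 3 steps (step 1 → step 3 → step 4); step 2 is a one-step branch that joins at step 3.

**Step 3 (key step).** The benzylation of the chelated magnesium enolate may be slow. The copper-catalysed coupling of left-over 7 with 8 may then use up the electrophile, and at higher concentrations of 7 some carbonyl addition may compete with ring opening. Fallback: the two bond formations are separated. Starting from 5 and 7, the copper-catalysed opening is run alone and quenched with aqueous NH4Cl to give methyl (4R)-2-oxo-4-(3,4,5-trimethoxybenzyl)oxolane-3-carboxylate F1, which is isolated. Its sodium enolate (NaH, DMF, 0 °C), which is not deactivated by chelation, is benzylated with 8, and the route is rejoined at 10.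

**Step 4.** Demethylation of the hindered quaternary ester may be incomplete, chloride or hydroxide may open the lactone at 150 °C, and the equilibration in wet DMSO may stop short of the thermodynamic ratio. Fallback: from 10, KOH in aqueous MeOH at reflux hydrolyses ester and lactone. Acidification with HCl recloses the ring to (4R)-3-(3,4-dimethoxybenzyl)-2-oxo-4-(3,4,5-trimethoxybenzyl)oxolane-3-carboxylic acid F2 (either C3 epimer). F2 is decarboxylated by heating in toluene, the resulting C3 epimers are equilibrated with DBU in toluene, and the route is rejoined at 12.

**Step 1.** Direct displacement of chloride before epoxide opening leads to the enantiomeric lactone and would erode the enantiomeric purity; dialkylation or oligomerisation of the malonate may lower the yield. The enantiomeric purity of 5 should be checked before it is used. Fallback: setting out from 1, the electrophile is changed to one that can react by only one pathway. (R)-Glycidol F3 is converted with Tf2O and 2,6-lutidine in CH2Cl2 at −40 °C into (S)-glycidyl triflate F4. The sodium salt of 1 (NaH, THF, 0 °C) displaces the triflate directly to give the same epoxide 3; catalytic NaOMe and warming complete the cyclisation and lactonisation, and the route is rejoined at 5.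

**Step 2.** Initiation may be sluggish and reductive homocoupling to the biaryl may compete with the electron-rich bromide, which would make the titre of 7, and with it the stoichiometry of step 3, unreliable. Fallback: from 6, bromine–lithium exchange with n-BuLi in THF at −78 °C gives 3,4,5-trimethoxyphenyllithium F5. Transmetalation with MgBr2·OEt2 then gives 7, where the route is rejoined.

## Further compounds

F1 | step 3 | methyl (4R)-2-oxo-4-(3,4,5-trimethoxybenzyl)oxolane-3-carboxylate (C3 epimers interconvert) | COC(=O)C1C(=O)OC[C@@H]1Cc1cc(OC)c(OC)c(OC)c1
F2 | step 4 | (4R)-3-(3,4-dimethoxybenzyl)-2-oxo-4-(3,4,5-trimethoxybenzyl)oxolane-3-carboxylic acid (either C3 epimer) | COc1ccc(CC2(C(=O)O)C(=O)OC[C@@H]2Cc2cc(OC)c(OC)c(OC)c2)cc1OC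
F3 | step 1 | (R)-glycidol, [(2R)-oxiran-2-yl]methanol | OC[C@@H]1CO1
F4 | step 1 | (S)-glycidyl triflate, [(2S)-oxiran-2-yl]methyl trifluoromethanesulfonate | O=S(=O)(OC[C@@H]1CO1)C(F)(F)F
F5 | step 2 | 3,4,5-trimethoxyphenyllithium | [Li]c1cc(OC)c(OC)c(OC)c1
A1 | alternative 1 | (R)-4-(3,4-dimethoxyphenyl)-2-(3,4,5-trimethoxybenzyl)but-3-yn-1-ol | COc1ccc(C#C[C@H](CO)Cc2cc(OC)c(OC)c(OC)c2)cc1OC
A2 | alternative 1 | (R,E)-3-(3,4-dimethoxybenzylidene)-4-(3,4,5-trimethoxybenzyl)oxolan-2-one | COc1ccc(/C=C2/C(=O)OC[C@@H]2Cc2cc(OC)c(OC)c(OC)c2)cc1OC
A3 | alternative 2 | (E)-3-(3,4,5-trimethoxyphenyl)prop-2-en-1-yl 2-diazo-3-(3,4-dimethoxyphenyl)propanoate | COc1ccc(CC(=[N+]=[N-])C(=O)OC/C=C/c2cc(OC)c(OC)c(OC)c2)cc1OC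
A4 | alternative 2 | (1S,5R,6S)-1-(3,4-dimethoxybenzyl)-6-(3,4,5-trimethoxyphenyl)-3-oxabicyclo[3.1.0]hexan-2-one | O=C1OC[C@@H]2[C@@H](c3cc(OC)c(OC)c(OC)c3)[C@]12Cc1ccc(OC)c(OC)c1
A5 | alternative 3 | 3-(3,4,5-trimethoxybenzyl)cyclobutan-1-one | COc1cc(CC2CC(=O)C2)cc(OC)c1OC
A6 | alternative 3 | (R)-4-(3,4,5-trimethoxybenzyl)oxolan-2-one | O=C1OC[C@H](Cc2cc(OC)c(OC)c(OC)c2)C1
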